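The numbers in the tables are calculated with constants of no real substance; noise was put on by code.

| flask | solid substrate | gas | remark | time |
|---|---|---|---|---|
| Friday's | 0.15 M | 15 mM (held) | the very flask that is asked about, followed so far |  |
| flask | 0.15 M | 15 mM (held) |  | 40 h |

Friday's run (percent of the solid substrate charged)

| time / h | target / % | isomer of the product A / % |
|---|---|---|
| 0.167 | 0 | 0.3 |
| 0.500 | 3.7 | 4.4 |
| 0.833 | 7.6 | 9.5 |
| 1.33 | 7.2 | 18.6 |
| 2.00 | 9.4 | 31.7 |
| 2.50 | 11.6 | 41.6 |
| 3.00 | 13.0 | 50.5 |

(scatter of a reading: 1 percentage point)

- solid substrate is a solid; its amount is given per volume of the solution
- at the start none of the gas is in solution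
- at the start none of the solid substrate is in solution
- what has only dissolved of solid substrate counts as not reacted
- the reaction counts as stopped when no species that holds the solid substrate changes by six tenths of a point or more over the second half of the time

- why nothing more happens at 40 h, or that something still does (for what has run out or reacted, a solid counts together with what of it has only dissolved) (it is still moving / all of the solid substrate has reacted / forward and back rates have come level)
- target at 40 h, in percent of the solid substrate charged
- isomer of the product A at 40 h, in percent of the solid substrate charged

In a one-step, one-way world the fraction left, the charge not found as target or isomer of the product A, falls to nothing and stops there. Friday's run on this very flask shows how it falls: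

left at 1.33 h = 74.2 %

left at 3.00 h = 36.5 %

drain = (74.2 % − 36.5 %) / (3.00 h − 1.33 h) = 0.226 h⁻¹

This drain, the share of the charge that leaves the fraction left each hour, is a reading and carries the scatter of its readings. Friday's curve runs straight, zero order in what is left. Drawn back, the line leaves the full charge at the start point; drawn on, it meets zero at the knee:

start point = 3.00 h − (1 − 36.5 %) / 0.226 h⁻¹ = 0.187 h

knee = 3.00 h + 36.5 % / 0.226 h⁻¹ = 4.62 h

The curve reckoned here is therefore a short flat start, one straight fall, a knee and a level. The asked time is about ten times the knee, so the flask should stand still by then. The height of the level isn't in these readings: a line ending at zero and one bending off above zero look alike up to 3.00 h.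

The forecast says all of the solid substrate has reacted, with 19 % of target and 81 % of isomer of the product A, on this ground: “They show no approach to equilibrium”.

At 40 h the flask holds 7.01 % of target and 73.6 % of isomer of the product A: forward and back rates have come level.

    gas ⇌ reagent, rate k1*(csat - [reagent]) (kL = 0.00450 s⁻¹)
    solid substrate ⇌ starting material, rate k2*(cs2 - [starting material]) while solid is left; crystals form when [starting material] > cs2 (solubility = 0.0880 M, k = 2.50 × 10⁻⁴ s⁻¹)
    starting material + reagent ⇌ target (K = 40.0 M⁻¹, k = 0.0380 M⁻¹ s⁻¹)
    target ⇌ isomer of the product B (K = 1.10, k = 2.10 × 10⁻⁴ s⁻¹)
    starting material + reagent ⇌ isomer of the product A (K = 420 M⁻¹, k = 0.0230 M⁻¹ s⁻¹)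

Over the second half of the time no substrate, intermediate or product in this flask moves by more than 0.0093 percentage points. The fraction left stands at 19.4 %, not at zero. The drain carries Friday's line down to that level at 3.76 h, but at 4.00 h the fraction left in this flask is 27.1 %, higher than the level, so the flask has bent off above the line. Taken as a concentration, the drain is 33.9 mM h⁻¹. If that rate is assumed to hold there, the neighbour flask with 0.090 M of solid substrate needs an estimated 2.14 h for the products it shows at 40 h, which are 7.01 % of target and 73.6 % of isomer of the product A.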